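**Retrosynthetic overview**

- C2–C1′ is cut last: an 8-alkyl-5-hydroxychromone plus a 4-silyloxyphenylboronic acid, joined by Rh-catalysed asymmetric 1,4-arylation, which sets C2 (S) by catalyst control.
- C2″–C3″ is the key cut. C2″ carries H, an isopropenyl group and two CH2 arms (C1″ to C8 of ring A, C3″ to the chain), which is the retron of an enantioselective SN2′ alkylation of an (E)-4-chloroprenyl group on C8 by a homomethallyl Grignard reagent. This step turns a C5 prenyl unit into the complete irregular C10 chain, creates the isopropenyl group and sets C2″ (R); its precursor has no stereocentre.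
- The (E)-4-chloroprenyl group comes from an 8-prenyl group by E-selective SeO2 oxidation and chlorination.
- The C8–C1″ bond comes from a 5-O-prenyl ether by a para-Claisen–Cope relay O5 → C6 → C8, which fixes C8 over C6.
- No ring is closed: the A/C benzopyranone is bought as 5,7-dihydroxychromone and only brought to the flavanone level when ring B is attached.

Key step: step 7

Assumption 1: 5,7-dihydroxy-4H-chromen-4-one is taken as a purchasable starting material.
Assumption 2: both antipodes of the phosphoramidite (step 7) and of MeO-F12-BIPHEP (step 8) are available; the sense of induction is checked on a model before scale-up and the antipode giving the stated face is used.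

**Step 1**
Reactants: 1 5,7-dihydroxy-4H-chromen-4-one
Product: 2 5-hydroxy-7-[tri(propan-2-yl)silyloxy]-4H-chromen-4-one
Conditions: TIPSCl (1.05 equiv), imidazole, DMF, 0 °C to rt
Reagents that add atoms: chlorotri(propan-2-yl)silane (TIPSCl), CC(C)[Si](Cl)(C(C)C)C(C)C
Why: Regioselective O-silylation: the 7-OH is the acidic, unhindered phenol, while the 5-OH is held in a hydrogen bond to C4=O and should stay free.

**Step 2**
Reactants: 2 5-hydroxy-7-[tri(propan-2-yl)silyloxy]-4H-chromen-4-one; 3 3-methylbut-2-en-1-ol (prenol)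
Product: 4 5-[(3-methylbut-2-en-1-yl)oxy]-7-[tri(propan-2-yl)silyloxy]-4H-chromen-4-one
Conditions: PPh3, DIAD, THF, 0 °C to rt
Reagents that add atoms: none
Why: Mitsunobu etherification alkylates the chelated but sufficiently acidic 5-OH at the primary allylic carbon under neutral conditions that leave the aryl silyl ether intact.

**Step 3**
Reactants: 4 5-[(3-methylbut-2-en-1-yl)oxy]-7-[tri(propan-2-yl)silyloxy]-4H-chromen-4-one
Product: 7 5-hydroxy-8-(3-methylbut-2-en-1-yl)-7-[tri(propan-2-yl)silyloxy]-4H-chromen-4-one, via C6 ortho-dienone 5 (not isolated), via C8 para-dienone 6 (not isolated)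
Conditions: Eu(fod)3 (10 mol%), NaHCO3, PhCl, 85 °C
Reagents that add atoms: none
Why: Eu(III)-catalysed para-Claisen–Cope rearrangement: a [3,3] shift O5→C6 gives the reverse-prenyl dienone 5, a second [3,3] shift C6→C8 gives 6, and enolisation restores the phenol; C8 is the only position para to O5, so the C8 attachment should be dictated by the mechanism.

**Step 4**
Reactants: 7 5-hydroxy-8-(3-methylbut-2-en-1-yl)-7-[tri(propan-2-yl)silyloxy]-4H-chromen-4-one
Product: 8 5-hydroxy-8-[(2E)-4-hydroxy-3-methylbut-2-en-1-yl]-7-[tri(propan-2-yl)silyloxy]-4H-chromen-4-one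
Conditions: SeO2 (0.3 equiv), t-BuOOH, salicylic acid (cat.), CH2Cl2, rt
Reagents that add atoms: selenium dioxide, O=[Se]=O (oxygen carrier, substoichiometric); tert-butyl hydroperoxide, CC(C)(C)OO (terminal oxidant)
Why: SeO2 allylic oxidation (ene reaction, then [2,3]-sigmatropic shift) attacks the methyl group trans to the chain of a trisubstituted alkene, so the (E)-allylic alcohol should form and the benzylic C1″ should stay untouched.

**Step 5**
Reactants: 8 5-hydroxy-8-[(2E)-4-hydroxy-3-methylbut-2-en-1-yl]-7-[tri(propan-2-yl)silyloxy]-4H-chromen-4-one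
Product: 10 8-[(2E)-4-chloro-3-methylbut-2-en-1-yl]-5-hydroxy-7-[tri(propan-2-yl)silyloxy]-4H-chromen-4-one, via allylic mesylate 9 (not isolated)
Conditions: MsCl (1.1 equiv), 2,4,6-collidine, LiCl, DMF, 0 °C
Reagents that add atoms: methanesulfonyl chloride, CS(=O)(=O)Cl (atoms only in 9); lithium chloride, [Li+].[Cl-]
Why: Mesylation of the primary allylic alcohol and in situ SN2 displacement by chloride should give the primary allylic chloride without allylic transposition or loss of E geometry; the chelated 5-OH is a poor nucleophile.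

**Step 6**
Reactants: 11 4-bromo-2-methylbut-1-ene
Product: 12 (3-methylbut-3-en-1-yl)magnesium bromide (solution in Et2O, titrated, used as such)
Conditions: Mg turnings, I2 (trace), Et2O, gentle reflux then rt
Reagents that add atoms: magnesium, [Mg]
Why: Grignard formation from a primary homoallylic bromide; the 1,1-disubstituted alkene is inert to the organomagnesium.

**Step 7**
Reactants: 10 8-[(2E)-4-chloro-3-methylbut-2-en-1-yl]-5-hydroxy-7-[tri(propan-2-yl)silyloxy]-4H-chromen-4-one; 12 (3-methylbut-3-en-1-yl)magnesium bromide (2.3 equiv)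
Product: 15 5-hydroxy-8-[(2R)-5-methyl-2-(prop-1-en-2-yl)hex-5-en-1-yl]-7-[tri(propan-2-yl)silyloxy]-4H-chromen-4-one, via chloride magnesium phenoxide 13 (not isolated), via product magnesium phenoxide 14 (not isolated)
Conditions: CuTC (5 mol%), BINOL-derived phosphoramidite with an N,N-bis[1-(2-methoxyphenyl)ethyl]amino group (6 mol%, antipode for Re-face delivery), CH2Cl2, −78 °C, 12 added over 3 h; aq. NH4Cl
Reagents that add atoms: none
Why: Transmetalation of 12 to the Cu(I)–phosphoramidite complex gives an alkylcuprate that binds the C2″=C3″ alkene anti to the C–Cl bond, adds oxidatively at the γ-carbon C2″ to a σ-allyl Cu(III) species and eliminates reductively before it can shift to the α-terminus, so the C2″–C3″ bond forms and the alkene moves into the isopropenyl position. The closest known reaction type is the Cu/phosphoramidite-catalysed enantioselective SN2′ alkylation of β-methyl-substituted (E)-allylic chlorides with primary alkyl Grignard reagents, which gives 1,1-disubstituted alkenes with an α-stereocentre. No ring is closed. The new stereocentre C2″ is controlled by the chiral ligand on copper alone: alkyl delivery to the Re face of C2″ gives R, the substrate has no other stereocentre, and the single E geometry from step 4 ensures that one ligand antipode leads to one enantiomer. The step needs γ- over α-selectivity, which the chloride leaving group, CuTC, CH2Cl2 at −78 °C and slow addition (low free Grignard) should secure. It also needs chemoselectivity over the pyranone: the first equivalent of 12 turns the 5-OH into the magnesium phenoxide 13 chelated to C4=O, a vinylogous carboxylate that should resist 1,2- and 1,4-addition, and the 7-O-silyl group keeps O7 from closing a dihydrobenzofuran by intramolecular SN2′.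

**Step 8**
Reactants: 15 5-hydroxy-8-[(2R)-5-methyl-2-(prop-1-en-2-yl)hex-5-en-1-yl]-7-[tri(propan-2-yl)silyloxy]-4H-chromen-4-one; 16 {4-[tert-butyl(dimethyl)silyloxy]phenyl}boronic acid (2 equiv)
Product: 17 (2S)-2-{4-[tert-butyl(dimethyl)silyloxy]phenyl}-5-hydroxy-8-[(2R)-5-methyl-2-(prop-1-en-2-yl)hex-5-en-1-yl]-7-[tri(propan-2-yl)silyloxy]-2,3-dihydro-4H-chromen-4-one
Conditions: [Rh(OH)((S)-MeO-F12-BIPHEP)]2 (3 mol% Rh), toluene/H2O 10:1, 30 °C
Reagents that add atoms: none
Why: Rh(I)-catalysed asymmetric 1,4-addition of an arylboronic acid to a chromone (Hayashi–Miyaura type): the aryl–Rh species carbometalates C2=C3 on the Re face of C2 under ligand control (expected sense by analogy with cyclic enones and (S)-biaryl bisphosphines) to give 2S independently of the remote C2″, the electron-poor bisphosphine allows a base-free low-temperature run that avoids retro-oxa-Michael opening, and the isolated 1,1-disubstituted alkenes do not insert.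

**Step 9**
Reactants: 17 (2S)-2-{4-[tert-butyl(dimethyl)silyloxy]phenyl}-5-hydroxy-8-[(2R)-5-methyl-2-(prop-1-en-2-yl)hex-5-en-1-yl]-7-[tri(propan-2-yl)silyloxy]-2,3-dihydro-4H-chromen-4-one
Product: 18 remangiflavanone A, (2S)-5,7-dihydroxy-2-(4-hydroxyphenyl)-8-[(2R)-5-methyl-2-(prop-1-en-2-yl)hex-5-en-1-yl]-2,3-dihydro-4H-chromen-4-one
Conditions: TBAF (2.5 equiv), AcOH (3 equiv), THF, 0 °C
Reagents that add atoms: none
Why: Fluoride cleavage of both aryl silyl ethers; the acetic acid buffer keeps the phenols protonated, which should prevent base-induced ring opening (epimerisation at C2), and no strong acid is present that could cyclise the 7-OH onto the isopropenyl group.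

**Compound list**

1 | 5,7-dihydroxy-4H-chromen-4-one | O=c1ccoc2cc(O)cc(O)c12 | starting material
2 | 5-hydroxy-7-[tri(propan-2-yl)silyloxy]-4H-chromen-4-one | O=c1ccoc2cc(O[Si](C(C)C)(C(C)C)C(C)C)cc(O)c12 | intermediate
3 | 3-methylbut-2-en-1-ol | CC(C)=CCO | starting material
4 | 5-[(3-methylbut-2-en-1-yl)oxy]-7-[tri(propan-2-yl)silyloxy]-4H-chromen-4-one | O=c1ccoc2cc(O[Si](C(C)C)(C(C)C)C(C)C)cc(OCC=C(C)C)c12 | intermediate
5 | 6-(2-methylbut-3-en-2-yl)-7-[tri(propan-2-yl)silyloxy]-4H-chromene-4,5(6H)-dione (C6 ortho-dienone, C6 unassigned) | O=C1C=COC2=C1C(=O)C(C(C)(C)C=C)C(O[Si](C(C)C)(C(C)C)C(C)C)=C2 | intermediate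
6 | 8-(3-methylbut-2-en-1-yl)-7-[tri(propan-2-yl)silyloxy]-4H-chromene-4,5(8H)-dione (C8 para-dienone, C8 unassigned) | O=C1C=COC2=C1C(=O)C=C(O[Si](C(C)C)(C(C)C)C(C)C)C2CC=C(C)C | intermediate
7 | 5-hydroxy-8-(3-methylbut-2-en-1-yl)-7-[tri(propan-2-yl)silyloxy]-4H-chromen-4-one | O=c1ccoc2c(CC=C(C)C)c(O[Si](C(C)C)(C(C)C)C(C)C)cc(O)c12 | intermediate
8 | 5-hydroxy-8-[(2E)-4-hydroxy-3-methylbut-2-en-1-yl]-7-[tri(propan-2-yl)silyloxy]-4H-chromen-4-one | O=c1ccoc2c(C/C=C(\C)CO)c(O[Si](C(C)C)(C(C)C)C(C)C)cc(O)c12 | intermediate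
9 | (2E)-4-{5-hydroxy-4-oxo-7-[tri(propan-2-yl)silyloxy]-4H-chromen-8-yl}-2-methylbut-2-en-1-yl methanesulfonate | O=c1ccoc2c(C/C=C(\C)COS(C)(=O)=O)c(O[Si](C(C)C)(C(C)C)C(C)C)cc(O)c12 | intermediate
10 | 8-[(2E)-4-chloro-3-methylbut-2-en-1-yl]-5-hydroxy-7-[tri(propan-2-yl)silyloxy]-4H-chromen-4-one | O=c1ccoc2c(C/C=C(\C)CCl)c(O[Si](C(C)C)(C(C)C)C(C)C)cc(O)c12 | intermediate
11 | 4-bromo-2-methylbut-1-ene | C=C(C)CCBr | starting material
12 | (3-methylbut-3-en-1-yl)magnesium bromide | C=C(C)CC[Mg]Br | intermediate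
13 | bromomagnesium 5-phenoxide of 10 | O=c1ccoc2c(C/C=C(\C)CCl)c(O[Si](C(C)C)(C(C)C)C(C)C)cc(O[Mg]Br)c12 | intermediate
14 | bromomagnesium 5-phenoxide of 15 | C=C(C)CC[C@H](Cc1c(O[Si](C(C)C)(C(C)C)C(C)C)cc(O[Mg]Br)c2c1occc2=O)C(=C)C | intermediate
15 | 5-hydroxy-8-[(2R)-5-methyl-2-(prop-1-en-2-yl)hex-5-en-1-yl]-7-[tri(propan-2-yl)silyloxy]-4H-chromen-4-one | C=C(C)CC[C@H](Cc1c(O[Si](C(C)C)(C(C)C)C(C)C)cc(O)c2c1occc2=O)C(=C)C | intermediate
16 | {4-[tert-butyl(dimethyl)silyloxy]phenyl}boronic acid | CC(C)(C)[Si](C)(C)Oc1ccc(B(O)O)cc1 | starting material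
17 | (2S)-2-{4-[tert-butyl(dimethyl)silyloxy]phenyl}-5-hydroxy-8-[(2R)-5-methyl-2-(prop-1-en-2-yl)hex-5-en-1-yl]-7-[tri(propan-2-yl)silyloxy]-2,3-dihydro-4H-chromen-4-one | C=C(C)CC[C@H](Cc1c(O[Si](C(C)C)(C(C)C)C(C)C)cc(O)c2c1O[C@H](c1ccc(O[Si](C)(C)C(C)(C)C)cc1)CC2=O)C(=C)C | intermediate
18 | remangiflavanone A, (2S)-5,7-dihydroxy-2-(4-hydroxyphenyl)-8-[(2R)-5-methyl-2-(prop-1-en-2-yl)hex-5-en-1-yl]-2,3-dihydro-4H-chromen-4-one | C=C(C)CC[C@H](Cc1c(O)cc(O)c2c1O[C@H](c1ccc(O)cc1)CC2=O)C(=C)C | target

**Step count**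

Total steps: 9 (eight on the main line plus the Grignard preparation).
Longest linear sequence: 8 steps (1, 2, 3, 4, 5, 7, 8, 9).

**Steps most likely to fail**

1. Step 7 (Cu-catalysed SN2′). The two CH2 groups on the γ-carbon may be poorly discriminated, giving low enantiofacial selectivity. α-Substitution may leak in, base may cause 1,4-elimination to a diene, or the organocopper may add to the pyranone despite the chelate. The fallback sets out from 8 and returns at 15. Sharpless asymmetric epoxidation of 8 (Ti(OiPr)4 in full equivalent because the 5-hydroxy-4-oxo chelate can bind titanium, L-(+)-diethyl tartrate, t-BuOOH, 4 Å MS, CH2Cl2, −20 °C) should give 5-hydroxy-8-{[(2S,3S)-3-(hydroxymethyl)-3-methyloxiran-2-yl]methyl}-7-[tri(propan-2-yl)silyloxy]-4H-chromen-4-one F1. Copper-catalysed opening with 12 (CuI, THF, −30 °C, excess for the two OH groups) should occur at the less substituted oxirane carbon C2″ with inversion and give the 1,2-diol F2, which already has the 2″R configuration. Thiocarbonyldiimidazole (DMAP, toluene) should give the cyclic thionocarbonate F3, and Corey–Winter olefination with 1,3-dimethyl-2-phenyl-1,3,2-diazaphospholidine (40 °C) should unveil the isopropenyl group and give 15.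

2. Step 8 (Rh-catalysed 1,4-arylation). The electron-rich 5-hydroxy-7-silyloxychromone may carbometalate slowly, the boronic acid may protodeboronate, and facial selectivity may erode through reversible ring opening. The fallback sets out from 15 and 16 and returns at 17. The aryl group is added without facial control ([Rh(OH)(cod)]2, dioxane/H2O, 50 °C) to give the C2-epimeric flavanone mixture F4. Asymmetric transfer hydrogenation used as a kinetic resolution ([Cp*RhCl(TsDPEN)], HCO2H/Et3N, the catalyst antipode that reduces the 2R epimer) should convert the unwanted epimer into the cis-(2R,4R)-flavan-4-ol F5 and leave 17, which is separated by chromatography.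

3. Step 4 (SeO2 oxidation). Over-oxidation to the enal, oxidation of the electron-rich chelated phenol, or incomplete conversion may occur. The fallback sets out from 7 and returns at 8. Oxidative cleavage of the prenyl alkene (OsO4 cat., NaIO4, 2,6-lutidine, dioxane/H2O) should give the arylacetaldehyde F6. Wittig olefination with 2-(triphenylphosphoranylidene)propanal (toluene, 80 °C) should give the (E)-enal F7, and Luche reduction (NaBH4, CeCl3·7H2O, MeOH, −78 °C) should reduce the aldehyde in preference to the pyranone carbonyl and give 8.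

**Further compounds**

F1 | step 7 | 5-hydroxy-8-{[(2S,3S)-3-(hydroxymethyl)-3-methyloxiran-2-yl]methyl}-7-[tri(propan-2-yl)silyloxy]-4H-chromen-4-one | O=c1ccoc2c(C[C@@H]3O[C@@]3(C)CO)c(O[Si](C(C)C)(C(C)C)C(C)C)cc(O)c12
F2 | step 7 | 8-{(2R)-2-[(2R)-1,2-dihydroxypropan-2-yl]-5-methylhex-5-en-1-yl}-5-hydroxy-7-[tri(propan-2-yl)silyloxy]-4H-chromen-4-one | C=C(C)CC[C@H](Cc1c(O[Si](C(C)C)(C(C)C)C(C)C)cc(O)c2c1occc2=O)[C@@](C)(O)CO
F3 | step 7 | 5-hydroxy-8-{(2R)-5-methyl-2-[(4R)-4-methyl-2-sulfanylidene-1,3-dioxolan-4-yl]hex-5-en-1-yl}-7-[tri(propan-2-yl)silyloxy]-4H-chromen-4-one | C=C(C)CC[C@H](Cc1c(O[Si](C(C)C)(C(C)C)C(C)C)cc(O)c2c1occc2=O)[C@]1(C)COC(=S)O1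
F4 | step 8 | (2RS)-2-{4-[tert-butyl(dimethyl)silyloxy]phenyl}-5-hydroxy-8-[(2R)-5-methyl-2-(prop-1-en-2-yl)hex-5-en-1-yl]-7-[tri(propan-2-yl)silyloxy]-2,3-dihydro-4H-chromen-4-one (mixture of C2 epimers) | C=C(C)CC[C@H](Cc1c(O[Si](C(C)C)(C(C)C)C(C)C)cc(O)c2c1OC(c1ccc(O[Si](C)(C)C(C)(C)C)cc1)CC2=O)C(=C)C
F5 | step 8 | (2R,4R)-2-{4-[tert-butyl(dimethyl)silyloxy]phenyl}-8-[(2R)-5-methyl-2-(prop-1-en-2-yl)hex-5-en-1-yl]-7-[tri(propan-2-yl)silyloxy]-3,4-dihydro-2H-chromene-4,5-diol | C=C(C)CC[C@H](Cc1c(O[Si](C(C)C)(C(C)C)C(C)C)cc(O)c2c1O[C@@H](c1ccc(O[Si](C)(C)C(C)(C)C)cc1)C[C@H]2O)C(=C)C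
F6 | step 4 | {5-hydroxy-4-oxo-7-[tri(propan-2-yl)silyloxy]-4H-chromen-8-yl}acetaldehyde | O=CCc1c(O[Si](C(C)C)(C(C)C)C(C)C)cc(O)c2c1occc2=O
F7 | step 4 | (2E)-4-{5-hydroxy-4-oxo-7-[tri(propan-2-yl)silyloxy]-4H-chromen-8-yl}-2-methylbut-2-enal | O=C/C(C)=C/Cc1c(O[Si](C(C)C)(C(C)C)C(C)C)cc(O)c2c1occc2=O
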